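Take one ratio: target in the ash run over target in the birch run at 20.0 min is 0.990, although ash holds 3.08 times the charge. At 1.2 equiv, then, the two target readings agree within their scatter, whatever the concentration. The substrate readings differ: the apparent first-order loss constant, read from the last reading of each run, is 0.0186 min⁻¹ in ash and 0.0144 min⁻¹ in birch.

| flask | substrate | coupling partner | remark | time |
|---|---|---|---|---|
| ash | 20 mM | 1.2 equiv | run made earlier |  |
| birch | 6.5 mM | 1.2 equiv | run made earlier |  |
| south-west | 13 mM | 1.20 equiv |  | 1.0 h |
| north-west | 13 mM | 2.00 equiv |  | 1.0 h |
| south-east | 13 mM | 3.00 equiv |  | 1.0 h |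

| run | time / min | target / % | substrate / % |
|---|---|---|---|
| ash | 5.00 | 2.7 | 91.4 |
| ash | 10.0 | 5.2 | 85.0 |
| ash | 15.0 | 7.8 | 77.0 |
| ash | 20.0 | 10.3 | 68.9 |
| birch | 2.50 | 1.0 | 96.7 |
| birch | 8.00 | 3.3 | 88.6 |
| birch | 15.0 | 7.7 | 80.8 |
| birch | 20.0 | 10.4 | 75.0 |

(each reading ± 0.5 percentage points)

- "hardly changes" means that all values lie within two and a half points (for a concentration: within two and a half percent of the largest)

- amount of target at the end, in percent of the substrate charged for south-west, north-west, south-east, in this order
- how the row runs (rises, then falls / rises all the way / falls all the way / falls, then rises / hardly changes)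

I assume the extra loss runs through the coupling partner, held constant (pseudo-first-order). The two runs then split the loss into a partner term of 0.262 M⁻¹ min⁻¹ times partner concentration and a partner-free term of 0.0123 min⁻¹. Their quotient is 47.1 mM, the crossover concentration: the partner level at which both losses are equal, read from the readings with their scatter. Partner level over crossover is the partner-to-free ratio.

Now solve the row at both ends. At the top end, the ash target line continues at 0.00515 min⁻¹ of the charge, giving 30.9% whatever the partner charge, a flat row. At the bottom end, target follows the substrate present at that same constant. Total loss is 0.0164 min⁻¹ in south-west and 0.0226 min⁻¹ in south-east, so target reaches 19.7% and 16.9%. The ash line stays straight as substrate falls to 68.9%, so the flasks should lie nearer the top. I commit to a row that falls gently.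

The forecast differs: 27%, 44%, 61%, rises all the way, reading “zero order in substrate and first order in partner”.

The flasks give 29.2%, 28.0%, 26.5%: the row falls all the way.

    substrate → target (k = 0.00540 min⁻¹)
    substrate + coupling partner → intermediate A (k = 0.190 M⁻¹ min⁻¹)
    substrate → intermediate B (k = 0.00780 min⁻¹)
    coupling partner + intermediate A → side product (k = 0.130 M⁻¹ min⁻¹)
    intermediate B → target (k = 0.00990 min⁻¹)

Partner level as charged over the crossover, a ratio of two loss rates read from the ash and birch runs, is 0.331 in south-west and 0.827 in south-east, and at 1.00 h the amount of intermediate A plus side product over that of target plus intermediate B stands at 0.214 in south-west and 0.536 in south-east. In south-west at that time, 21.6% stands as intermediate B beside 29.2% target, and intermediate B is still made 1.40 times as fast as it is used up.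

(The data were computed for an exercise; scatter was added.)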